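The route rests on cutting the hydroazulene at C6–C10 and C2–C3. Ring carbons C3–C6, with the methyl on C3 and the five-ring branch on C6, are read as a 2-methyl-5-alkylfuran, and C10–C1–C2, a ketone flanked by the quaternary carbon, as an oxyallyl cation. One intramolecular (4+3) cycloaddition then closes the seven-membered ring (C10-C1-C2-C3-C4-C5-C6) and the five-membered ring (C6-C7-C8-C9-C10), sets quaternary C10 against C7 and leaves a C3–O–C6 bridge that later unveils the C2=C3 alkene. The precursor is a tertiary α-chloro methyl ketone tethered through C9–C8–C7 to a 2-methylfuran, C7 carrying a ketal-masked acetyl group.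

Key step: step 6

Remark: locants C1–C10 are those of the target bicycle (C1 acetoxy carbon, C2 and C3 epoxide carbons, C6 and C10 ring-fusion carbons, C7 side-chain carbon); β is the face of H-6, of the C7 side chain and of both ring oxygens in the target, α the face of the C10 methyl; bicyclic compounds from 12 on are named as hydroazulenes with these locants.
Remark: the side chain is taken as (2Z,4E), that is, C7 and the vinyl carbon are cis on the trisubstituted alkene, as the SMILES string requires.

Step 1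
Reactants: 1 2-(2-bromoethyl)-2-methyl-1,3-dioxolane
Product: 2 2-ethenyl-2-methyl-1,3-dioxolane
Conditions: KOt-Bu, THF, 0 → 23 °C
Reagents that add atoms: none
Why: E2 dehydrobromination of the primary bromide by a hindered alkoxide should give the ketal of methyl vinyl ketone, the ketal being inert to base.

Step 2
Reactants: 2 2-ethenyl-2-methyl-1,3-dioxolane; 3 (E)-but-2-enal
Product: 4 (E)-3-(2-methyl-1,3-dioxolan-2-yl)prop-2-enal
Conditions: RuCl2(H2IMes)(=CH-C6H4-2-Oi-Pr) (5 mol %; second-generation phosphine-free ruthenium benzylidene, H2IMes = 1,3-dimesitylimidazolidin-2-ylidene), 3 (3 equiv), CH2Cl2, 40 °C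
Reagents that add atoms: none
Why: Olefin cross-metathesis between the vinyl ketal, which is slow to homodimerise because its allylic carbon is fully substituted, and the enal is driven by loss of propene and should give the E-enal under thermodynamic control.

Step 3
Reactants: 4 (E)-3-(2-methyl-1,3-dioxolan-2-yl)prop-2-enal; 5 2-methylfuran
Product: 6 (3R)-3-(2-methyl-1,3-dioxolan-2-yl)-3-(5-methylfuran-2-yl)propanal
Conditions: (2S,5S)-5-benzyl-2-tert-butyl-3-methylimidazolidin-4-one·CF3CO2H (20 mol %), 5 (3 equiv), CH2Cl2/i-PrOH (85:15), −30 °C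
Reagents that add atoms: none
Why: In this iminium-catalysed Friedel–Crafts alkylation the furan attacks through C5 the β-carbon of the E-iminium ion on the face left open by the benzyl group, which sets C7 as R; the γ-carbon has no hydrogen, so no dienamine can form, and the two ketal oxygens offset electronically what the quaternary centre costs sterically.

Step 4
Reactants: 6 (3R)-3-(2-methyl-1,3-dioxolan-2-yl)-3-(5-methylfuran-2-yl)propanal; 7 3-(triphenylphosphoranylidene)butan-2-one
Product: 8 (3E,6R)-3-methyl-6-(2-methyl-1,3-dioxolan-2-yl)-6-(5-methylfuran-2-yl)hex-3-en-2-one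
Conditions: toluene, 80 °C
Reagents that add atoms: none
Why: Wittig olefination with a stabilised α-branched ylide should give the E-trisubstituted enone, and C7, which is not acidic, is untouched.

Step 5
Reactants: 8 (3E,6R)-3-methyl-6-(2-methyl-1,3-dioxolan-2-yl)-6-(5-methylfuran-2-yl)hex-3-en-2-one
Product: 10 (6R)-3-chloro-3-methyl-6-(2-methyl-1,3-dioxolan-2-yl)-6-(5-methylfuran-2-yl)hexan-2-one as a mixture of C3 epimers, via triethylsilyl enol ether 9 (not isolated)
Conditions: Et3SiH, RhCl(PPh3)3 (2 mol %), toluene, 50 °C; then N-chlorosuccinimide, THF, 0 °C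
Reagents that add atoms: N-chlorosuccinimide, O=C1CCC(=O)N1Cl
Why: 1,4-Hydrosilylation of the enone (monovalent rhodium, monohydrosilane) fixes the enol ether regiospecifically toward the future C10, and electrophilic chlorination of this tetrasubstituted silyl enol ether is much faster than attack on the furan; the configuration at the chlorinated carbon is irrelevant because it is ionised in the next step.

Step 6
Reactants: 10 (6R)-3-chloro-3-methyl-6-(2-methyl-1,3-dioxolan-2-yl)-6-(5-methylfuran-2-yl)hexan-2-one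
Product: 12 3,6-epoxy-3,10α-dimethyl-7β-(2-methyl-1,3-dioxolan-2-yl)hydroazul-4-en-1-one with the C3–O–C6 bridge on the β face, via oxyallyl cation 11 (not isolated)
Conditions: Et3N (3 equiv), CF3CH2OH, 0.02 M, 0 → 23 °C
Reagents that add atoms: none
Why: Triethylamine enolises the ketone toward its methyl group (C2) and the ionising solvent assists loss of chloride from tertiary C10, giving the 2-oxidoallyl cation 11 (C10–C1–C2), which the furan captures across its 2,5-positions (C6 and C3), concertedly or in two fast steps; the closest known reaction type is the intramolecular (4+3) cycloaddition of furans with oxyallyl cations generated from α-chloroketones by amine base in a fluorinated alcohol. The seven-membered ring (C10-C1-C2-C3-C4-C5-C6) closes by suprafacial bonding of the allyl termini C10 and C2 to C6 and C3 of one furan face, the five-membered ring (C6-C7-C8-C9-C10) closes through the same C6–C10 bond as a 5-exo closure held by the three-carbon tether, and the furan oxygen remains as the C3–O–C6 bridge. The tether can only take the outward position on C10 of the cation, so the C10 methyl points inward, and C10 is set by C7: with H-7 eclipsing furan H-5 (least allylic strain) the dioxolanyl group lies on the furan-oxygen side, and the inward methyl avoids it by taking the other face of the forming cyclopentane, so the extended mode should place C10–CH3 trans to the C7 substituent and the bridge cis to it (β). C3 and C6 follow from the suprafacial addition and are temporary. The step needs diastereofacial selectivity (C7/C10 trans) and preference for cycloaddition over solvent capture or Favorskii rearrangement; the bulky, fully substituted ketal carbon on C7 secures the first, the five-membered tether and high dilution the second.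

Step 7
Reactants: 12 3,6-epoxy-3,10α-dimethyl-7β-(2-methyl-1,3-dioxolan-2-yl)hydroazul-4-en-1-one
Product: 13 6β-hydroxy-3,10α-dimethyl-7β-(2-methyl-1,3-dioxolan-2-yl)hydroazula-2,4-dien-1-one
Conditions: DBU (1.0 equiv), CH2Cl2, 23 °C
Reagents that add atoms: none
Why: In this E1cB (retro-oxa-Michael) opening only C2 carries α-hydrogens because C10 is quaternary, so loss of the β-oxygen from C3 is regiochemically unique and is driven by release of bicyclic strain and by the new C2=C3–C4=C5 dienone conjugation, the oxygen staying on C6 as a tertiary alcohol.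

Step 8
Reactants: 13 6β-hydroxy-3,10α-dimethyl-7β-(2-methyl-1,3-dioxolan-2-yl)hydroazula-2,4-dien-1-one
Product: 14 6β-hydroxy-3,10α-dimethyl-7β-(2-methyl-1,3-dioxolan-2-yl)hydroazul-2-en-1-one
Conditions: [Rh(nbd)(dppb)]BF4 (5 mol %; nbd = norbornadiene, dppb = Ph2P(CH2)4PPh2), H2 (3 atm), CH2Cl2, 23 °C
Reagents that add atoms: none
Why: In this hydroxyl-directed homogeneous hydrogenation with cationic monovalent rhodium the tertiary allylic hydroxyl on C6 binds the metal and delivers hydrogen to the adjacent disubstituted C4=C5 bond, while the trisubstituted, electron-poor C2=C3 bond should not react.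

Step 9
Reactants: 14 6β-hydroxy-3,10α-dimethyl-7β-(2-methyl-1,3-dioxolan-2-yl)hydroazul-2-en-1-one
Product: 15 3,10α-dimethyl-7β-(2-methyl-1,3-dioxolan-2-yl)hydroazula-2,5-dien-1-one
Conditions: methyl N-(triethylammoniosulfonyl)carbamate, toluene, 60 °C
Reagents that add atoms: none
Why: The Burgess dehydration is a syn elimination, and the β-hydroxyl on C6 has a syn hydrogen only on C5 (H-7 is on the α face and C10 is quaternary), so the C5=C6 alkene should form under neutral conditions that spare the ketal.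

Step 10
Reactants: 15 3,10α-dimethyl-7β-(2-methyl-1,3-dioxolan-2-yl)hydroazula-2,5-dien-1-one
Product: 16 3,10α-dimethyl-7β-(2-methyl-1,3-dioxolan-2-yl)-6β-H-hydroazul-2-en-1-one (trans-fused)
Conditions: [Ir(cod)(PCy3)(py)]PF6 (5 mol %; cod = 1,5-cyclooctadiene), H2 (1 atm), CH2Cl2, 0 → 23 °C, stopped after one equivalent of H2
Reagents that add atoms: none
Why: In this directed homogeneous hydrogenation with cationic monovalent iridium the electron-rich C5=C6 bond should be reduced before the conjugated, electron-poor C2=C3 bond, and hydrogen is delivered to the β face because the α face is covered by the C10 methyl and the dioxolane oxygens of the β-oriented C7 substituent bind the metal, which sets H-6 β, trans to the C10 methyl.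

Step 11
Reactants: 16 3,10α-dimethyl-7β-(2-methyl-1,3-dioxolan-2-yl)-6β-H-hydroazul-2-en-1-one
Product: 17 3,10α-dimethyl-7β-(2-methyl-1,3-dioxolan-2-yl)-6β-H-hydroazul-2-en-1β-ol
Conditions: (S)-2-methyl-CBS-oxazaborolidine (0.3 equiv), BH3·SMe2, THF, −30 °C
Reagents that add atoms: none
Why: In this CBS reduction (1,2-selective on enones) the fully substituted C10 acts as the large group and the vinyl carbon C2 as the small one, so the (S)-catalyst should deliver hydride to the α face and set the C1 hydroxyl β under reagent control.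

Step 12
Reactants: 17 3,10α-dimethyl-7β-(2-methyl-1,3-dioxolan-2-yl)-6β-H-hydroazul-2-en-1β-ol
Product: 18 1β-(tert-butyldimethylsilyloxy)-3,10α-dimethyl-7β-(2-methyl-1,3-dioxolan-2-yl)-6β-H-hydroazul-2-ene
Conditions: t-BuMe2SiOSO2CF3, 2,6-lutidine, CH2Cl2, −78 °C
Reagents that add atoms: tert-butyldimethylsilyl trifluoromethanesulfonate, CC(C)(C)[Si](C)(C)OS(=O)(=O)C(F)(F)F
Why: Silylation of the hindered allylic alcohol with the silyl triflate and a hindered pyridine base is fast at −78 °C, where the ketal survives, and protects the hydroxyl from the electrophiles and the oxidant of steps 14 and 17.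

Step 13
Reactants: 18 1β-(tert-butyldimethylsilyloxy)-3,10α-dimethyl-7β-(2-methyl-1,3-dioxolan-2-yl)-6β-H-hydroazul-2-ene
Product: 19 7β-acetyl-1β-(tert-butyldimethylsilyloxy)-3,10α-dimethyl-6β-H-hydroazul-2-ene
Conditions: pyridinium p-toluenesulfonate, acetone/H2O (9:1), 50 °C
Reagents that add atoms: water, O
Why: Mild acid-catalysed ketal hydrolysis is safe here because the silyl ether and the isolated alkene tolerate it and no epoxide is present yet, and C7, now α to a ketone, already has the more stable configuration (acetyl trans to C5).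

Step 14
Reactants: 19 7β-acetyl-1β-(tert-butyldimethylsilyloxy)-3,10α-dimethyl-6β-H-hydroazul-2-ene
Product: 22 methyl 3-[1β-(tert-butyldimethylsilyloxy)-3,10α-dimethyl-6β-H-hydroazul-2-en-7β-yl]prop-2-ynoate, via enol diethyl phosphate 20 (not isolated), via lithium acetylide 21 (not isolated)
Conditions: LiN(i-Pr)2 (1.1 equiv), THF, −78 °C; ClP(O)(OEt)2; LiN(i-Pr)2 (2.3 equiv), −78 → 0 °C; ClCO2Me, −78 °C
Reagents that add atoms: methyl chloroformate, COC(=O)Cl
Why: Kinetic enolisation at the methyl group (tertiary H-7 is not removed at −78 °C), O-phosphorylation and base-induced elimination of the enol phosphate convert the methyl ketone into the terminal alkyne, whose lithium acetylide is acylated in the same flask.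

Step 15
Reactants: 22 methyl 3-[1β-(tert-butyldimethylsilyloxy)-3,10α-dimethyl-6β-H-hydroazul-2-en-7β-yl]prop-2-ynoate
Product: 23 methyl (Z)-3-[1β-(tert-butyldimethylsilyloxy)-3,10α-dimethyl-6β-H-hydroazul-2-en-7β-yl]but-2-enoate
Conditions: Me2CuLi (2 equiv), THF, −78 °C; MeOH, −78 °C
Reagents that add atoms: lithium dimethylcuprate, [Li+].C[Cu-]C
Why: Conjugate addition of a lithium dialkylcuprate to a 2-alkynoate is a syn carbocupration at −78 °C, so methyl and hydrogen end cis and C7 lies cis to the ester (Z), and protonation at low temperature prevents isomerisation of the alkenylcopper.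

Step 16
Reactants: 23 methyl (Z)-3-[1β-(tert-butyldimethylsilyloxy)-3,10α-dimethyl-6β-H-hydroazul-2-en-7β-yl]but-2-enoate
Product: 24 (Z)-3-[1β-(tert-butyldimethylsilyloxy)-3,10α-dimethyl-6β-H-hydroazul-2-en-7β-yl]but-2-en-1-ol
Conditions: i-Bu2AlH (2.5 equiv), CH2Cl2, −78 °C
Reagents that add atoms: none
Why: 1,2-Reduction of the enoate by the aluminium hydride gives the allylic alcohol without touching the Z alkene or the silyl ether.

Step 17
Reactants: 24 (Z)-3-[1β-(tert-butyldimethylsilyloxy)-3,10α-dimethyl-6β-H-hydroazul-2-en-7β-yl]but-2-en-1-ol; 25 methyl (triphenylphosphoranylidene)acetate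
Product: 27 methyl (2E,4Z)-5-[1β-(tert-butyldimethylsilyloxy)-3,10α-dimethyl-6β-H-hydroazul-2-en-7β-yl]hexa-2,4-dienoate, via Z-enal 26 (not isolated)
Conditions: MnO2 (20 equiv), 25 (1.5 equiv), CH2Cl2, 23 °C
Reagents that add atoms: none
Why: Allylic oxidation with in situ Wittig trapping by a stabilised ylide consumes the Z-enal as it forms, which limits Z-to-E isomerisation, and the new disubstituted alkene should be E.

Step 18
Reactants: 27 methyl (2E,4Z)-5-[1β-(tert-butyldimethylsilyloxy)-3,10α-dimethyl-6β-H-hydroazul-2-en-7β-yl]hexa-2,4-dienoate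
Product: 28 methyl (2E,4Z)-5-[1β-hydroxy-3,10α-dimethyl-6β-H-hydroazul-2-en-7β-yl]hexa-2,4-dienoate
Conditions: Bu4NF, THF, 23 °C
Reagents that add atoms: none
Why: Fluoride-mediated desilylation frees the C1 hydroxyl that the next step needs as a directing group.

Step 19
Reactants: 28 methyl (2E,4Z)-5-[1β-hydroxy-3,10α-dimethyl-6β-H-hydroazul-2-en-7β-yl]hexa-2,4-dienoate
Product: 29 methyl (2E,4Z)-5-[2β,3β-epoxy-1β-hydroxy-3,10α-dimethyl-6β-H-hydroazulan-7β-yl]hexa-2,4-dienoate
Conditions: VO(acac)2 (5 mol %), t-BuOOH, CH2Cl2, 0 °C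
Reagents that add atoms: tert-butyl hydroperoxide, CC(C)(C)OO
Why: In this hydroxyl-directed vanadium-catalysed epoxidation the allylic alcohol binds the metal peroxide and oxygen is delivered to C2=C3 syn to the 1β-hydroxyl, as is usual for allylic alcohols in five- to seven-membered rings, while the electron-poor dienoate is not attacked.

Step 20
Reactants: 29 methyl (2E,4Z)-5-[2β,3β-epoxy-1β-hydroxy-3,10α-dimethyl-6β-H-hydroazulan-7β-yl]hexa-2,4-dienoate
Product: 30 2β,3β-epoxy-7β-[(2Z,4E)-6-hydroxy-6-methylhepta-2,4-dien-2-yl]-3,10α-dimethyl-6β-H-hydroazulan-1β-ol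
Conditions: MeLi (4 equiv), THF, −78 → −30 °C
Reagents that add atoms: methyllithium, [Li]C
Why: Double 1,2-addition of methyllithium to the methyl ester gives the tertiary alcohol; the C1 alkoxide formed first cannot open the cis epoxide (no backside access), and the trisubstituted epoxide is inert at low temperature.

Step 21
Reactants: 30 2β,3β-epoxy-7β-[(2Z,4E)-6-hydroxy-6-methylhepta-2,4-dien-2-yl]-3,10α-dimethyl-6β-H-hydroazulan-1β-ol
Product: 31 target, the 1β-acetate of 30
Conditions: Ac2O, pyridine, 4-(dimethylamino)pyridine (cat.), CH2Cl2, 0 → 23 °C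
Reagents that add atoms: acetic anhydride, CC(=O)OC(C)=O
Why: Nucleophile-catalysed acylation should acetylate the secondary C1 alcohol and leave the tertiary allylic alcohol untouched.

Compound list
1 | 2-(2-bromoethyl)-2-methyl-1,3-dioxolane | CC1(CCBr)OCCO1 | starting material
2 | 2-ethenyl-2-methyl-1,3-dioxolane | C=CC1(C)OCCO1 | intermediate
3 | (E)-but-2-enal | C/C=C/C=O | starting material
4 | (E)-3-(2-methyl-1,3-dioxolan-2-yl)prop-2-enal | O=C/C=C/C1(C)OCCO1 | intermediate
5 | 2-methylfuran | Cc1ccco1 | starting material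
6 | (3R)-3-(2-methyl-1,3-dioxolan-2-yl)-3-(5-methylfuran-2-yl)propanal | Cc1ccc(o1)[C@H](C2(C)OCCO2)CC=O | intermediate
7 | 3-(triphenylphosphoranylidene)butan-2-one | CC(=O)C(C)=P(c1ccccc1)(c1ccccc1)c1ccccc1 | starting material
8 | (3E,6R)-3-methyl-6-(2-methyl-1,3-dioxolan-2-yl)-6-(5-methylfuran-2-yl)hex-3-en-2-one | Cc1ccc(o1)[C@H](C2(C)OCCO2)C/C=C(\C)C(C)=O | intermediate
9 | triethylsilyl enol ether of the saturated ketone, (6R)-3-methyl-6-(2-methyl-1,3-dioxolan-2-yl)-6-(5-methylfuran-2-yl)-2-(triethylsilyloxy)hex-2-ene, either alkene isomer (formed in the flask) | Cc1ccc(o1)[C@H](C2(C)OCCO2)CCC(C)=C(C)O[Si](CC)(CC)CC | intermediate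
10 | (6R)-3-chloro-3-methyl-6-(2-methyl-1,3-dioxolan-2-yl)-6-(5-methylfuran-2-yl)hexan-2-one, both C3 epimers | Cc1ccc(o1)[C@H](C2(C)OCCO2)CCC(C)(Cl)C(C)=O | intermediate
11 | 2-oxidoallyl (oxyallyl) cation C10–C1–C2 derived from 10 (formed in the flask) | Cc1ccc(o1)[C@H](C2(C)OCCO2)CC[C+](C)C([O-])=C | intermediate
12 | 3,6-epoxy-3,10α-dimethyl-7β-(2-methyl-1,3-dioxolan-2-yl)hydroazul-4-en-1-one, C3–O–C6 bridge β | O=C1C[C@@]2(C)C=C[C@@]3(O2)[C@H](C4(C)OCCO4)CC[C@]13C | intermediate
13 | 6β-hydroxy-3,10α-dimethyl-7β-(2-methyl-1,3-dioxolan-2-yl)hydroazula-2,4-dien-1-one | O=C1C=C(C)C=C[C@@]2(O)[C@H](C3(C)OCCO3)CC[C@]12C | intermediate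
14 | 6β-hydroxy-3,10α-dimethyl-7β-(2-methyl-1,3-dioxolan-2-yl)hydroazul-2-en-1-one | O=C1C=C(C)CC[C@@]2(O)[C@H](C3(C)OCCO3)CC[C@]12C | intermediate
15 | 3,10α-dimethyl-7β-(2-methyl-1,3-dioxolan-2-yl)hydroazula-2,5-dien-1-one | O=C1C=C(C)CC=C2[C@H](C3(C)OCCO3)CC[C@]12C | intermediate
16 | 3,10α-dimethyl-7β-(2-methyl-1,3-dioxolan-2-yl)-6β-H-hydroazul-2-en-1-one (trans-fused) | O=C1C=C(C)CC[C@H]2[C@H](C3(C)OCCO3)CC[C@]12C | intermediate
17 | 3,10α-dimethyl-7β-(2-methyl-1,3-dioxolan-2-yl)-6β-H-hydroazul-2-en-1β-ol | O[C@@H]1C=C(C)CC[C@H]2[C@H](C3(C)OCCO3)CC[C@]12C | intermediate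
18 | 1β-(tert-butyldimethylsilyloxy)-3,10α-dimethyl-7β-(2-methyl-1,3-dioxolan-2-yl)-6β-H-hydroazul-2-ene | CC(C)(C)[Si](C)(C)O[C@@H]1C=C(C)CC[C@H]2[C@H](C3(C)OCCO3)CC[C@]12C | intermediate
19 | 7β-acetyl-1β-(tert-butyldimethylsilyloxy)-3,10α-dimethyl-6β-H-hydroazul-2-ene | CC(C)(C)[Si](C)(C)O[C@@H]1C=C(C)CC[C@H]2[C@H](C(C)=O)CC[C@]12C | intermediate
20 | enol diethyl phosphate of 19, 7β-[1-(diethoxyphosphoryloxy)ethenyl] compound (formed in the flask) | CC(C)(C)[Si](C)(C)O[C@@H]1C=C(C)CC[C@H]2[C@H](C(=C)OP(=O)(OCC)OCC)CC[C@]12C | intermediate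
21 | lithium acetylide, 7β-(lithioethynyl) compound (formed in the flask) | CC(C)(C)[Si](C)(C)O[C@@H]1C=C(C)CC[C@H]2[C@H](C#C[Li])CC[C@]12C | intermediate
22 | methyl 3-[1β-(tert-butyldimethylsilyloxy)-3,10α-dimethyl-6β-H-hydroazul-2-en-7β-yl]prop-2-ynoate | CC(C)(C)[Si](C)(C)O[C@@H]1C=C(C)CC[C@H]2[C@H](C#CC(=O)OC)CC[C@]12C | intermediate
23 | methyl (Z)-3-[1β-(tert-butyldimethylsilyloxy)-3,10α-dimethyl-6β-H-hydroazul-2-en-7β-yl]but-2-enoate | CC(C)(C)[Si](C)(C)O[C@@H]1C=C(C)CC[C@H]2[C@H](/C(C)=C\C(=O)OC)CC[C@]12C | intermediate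
24 | (Z)-3-[1β-(tert-butyldimethylsilyloxy)-3,10α-dimethyl-6β-H-hydroazul-2-en-7β-yl]but-2-en-1-ol | CC(C)(C)[Si](C)(C)O[C@@H]1C=C(C)CC[C@H]2[C@H](/C(C)=C\CO)CC[C@]12C | intermediate
25 | methyl (triphenylphosphoranylidene)acetate | COC(=O)C=P(c1ccccc1)(c1ccccc1)c1ccccc1 | starting material
26 | (Z)-3-[1β-(tert-butyldimethylsilyloxy)-3,10α-dimethyl-6β-H-hydroazul-2-en-7β-yl]but-2-enal (formed in the flask) | CC(C)(C)[Si](C)(C)O[C@@H]1C=C(C)CC[C@H]2[C@H](/C(C)=C\C=O)CC[C@]12C | intermediate
27 | methyl (2E,4Z)-5-[1β-(tert-butyldimethylsilyloxy)-3,10α-dimethyl-6β-H-hydroazul-2-en-7β-yl]hexa-2,4-dienoate | CC(C)(C)[Si](C)(C)O[C@@H]1C=C(C)CC[C@H]2[C@H](/C(C)=C\C=C\C(=O)OC)CC[C@]12C | intermediate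
28 | methyl (2E,4Z)-5-[1β-hydroxy-3,10α-dimethyl-6β-H-hydroazul-2-en-7β-yl]hexa-2,4-dienoate | O[C@@H]1C=C(C)CC[C@H]2[C@H](/C(C)=C\C=C\C(=O)OC)CC[C@]12C | intermediate
29 | methyl (2E,4Z)-5-[2β,3β-epoxy-1β-hydroxy-3,10α-dimethyl-6β-H-hydroazulan-7β-yl]hexa-2,4-dienoate | O[C@@H]1[C@@H]2O[C@]2(C)CC[C@H]2[C@H](/C(C)=C\C=C\C(=O)OC)CC[C@]12C | intermediate
30 | 2β,3β-epoxy-7β-[(2Z,4E)-6-hydroxy-6-methylhepta-2,4-dien-2-yl]-3,10α-dimethyl-6β-H-hydroazulan-1β-ol | O[C@@H]1[C@@H]2O[C@]2(C)CC[C@H]2[C@H](/C(C)=C\C=C\C(C)(C)O)CC[C@]12C | intermediate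
31 | CNP0265175.1, (1S,2S,3R,6S,7R,10S)-2,3-epoxy-7-[(2Z,4E)-6-hydroxy-6-methylhepta-2,4-dien-2-yl]-3,10-dimethylhydroazulan-1-yl acetate (target locants) | CC(=O)O[C@@H]1[C@@H]2O[C@]2(C)CC[C@H]2[C@H](/C(C)=C\C=C\C(C)(C)O)CC[C@]12C | target

Total step count: 21. Longest linear sequence: 21 steps (1 to 31; the route is linear).

Steps most likely to fail

Step 6 (key step). The cation may be captured by the solvent or rearrange (Favorskii) faster than it cyclises, or the compact and extended modes may compete, so that facial discrimination across the tether is poor and C10 forms with its methyl cis to the C7 group. Fallback: from 10, kinetic enolisation toward the methyl group and O-silylation (LiN(i-Pr)2, Me3SiCl, THF, −78 °C) should give the 2-(trimethylsilyloxy)allyl chloride F1. ZnCl2 in CH2Cl2 at −78 → 0 °C then ionises the tertiary allylic chloride to a 2-silyloxyallyl cation. This more electrophilic species reacts at low temperature in a non-nucleophilic medium and is known to favour the extended mode. The same intramolecular (4+3) cycloaddition followed by loss of Me3SiCl returns to 12.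

Step 10. The catalyst may fail to discriminate between the two trisubstituted alkenes, may move the C5=C6 bond into conjugation, or may deliver hydrogen to the α face, giving the cis ring fusion. Fallback: from 15, the C1 ketone is reduced first ((S)-2-methyl-CBS-oxazaborolidine, BH3·SMe2) to the 1β-dienol F2. VO(acac)2/t-BuOOH then epoxidises only the allylic C2=C3 bond, syn to the hydroxyl, giving the epoxy alcohol F3, in which C2–C3 is masked. [Ir(cod)(PCy3)(py)]PF6/H2, now bound by the 1β-hydroxyl (homoallylic to C5=C6), delivers hydrogen to the β face to give the saturated epoxy alcohol F4. Silylation (t-BuMe2SiOSO2CF3, 2,6-lutidine) gives the silyl ether F5, and stereospecific deoxygenation of the epoxide with the low-valent tungsten reagent from WCl6 and n-BuLi (THF) regenerates C2=C3 and returns to 18.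

Step 11. Reagent-controlled delivery of hydride to the α face has to override the substrate bias (attack anti to the C10 methyl), so the facial selectivity may be poor or reversed. Fallback: from 16, Luche reduction (NaBH4, CeCl3·7H2O, MeOH, −78 °C) under substrate control should give the 1α-alcohol F6. Mitsunobu inversion (PPh3, i-PrO2C–N=N–CO2i-Pr, 4-nitrobenzoic acid, toluene), with the nucleophile entering from the β face away from the C10 methyl, gives the 1β-(4-nitrobenzoate) F7. Methanolysis (K2CO3, MeOH) returns to 17.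

Further compounds
F1 | step 6 | (6R)-3-chloro-3-methyl-6-(2-methyl-1,3-dioxolan-2-yl)-6-(5-methylfuran-2-yl)-2-(trimethylsilyloxy)hex-1-ene | Cc1ccc(o1)[C@H](C2(C)OCCO2)CCC(C)(Cl)C(=C)O[Si](C)(C)C
F2 | step 10 | 3,10α-dimethyl-7β-(2-methyl-1,3-dioxolan-2-yl)hydroazula-2,5-dien-1β-ol | O[C@@H]1C=C(C)CC=C2[C@H](C3(C)OCCO3)CC[C@]12C
F3 | step 10 | 2β,3β-epoxy-3,10α-dimethyl-7β-(2-methyl-1,3-dioxolan-2-yl)hydroazul-5-en-1β-ol | O[C@@H]1[C@@H]2O[C@]2(C)CC=C2[C@H](C3(C)OCCO3)CC[C@]12C
F4 | step 10 | 2β,3β-epoxy-3,10α-dimethyl-7β-(2-methyl-1,3-dioxolan-2-yl)-6β-H-hydroazulan-1β-ol | O[C@@H]1[C@@H]2O[C@]2(C)CC[C@H]2[C@H](C3(C)OCCO3)CC[C@]12C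
F5 | step 10 | 1β-(tert-butyldimethylsilyloxy)-2β,3β-epoxy-3,10α-dimethyl-7β-(2-methyl-1,3-dioxolan-2-yl)-6β-H-hydroazulane | CC(C)(C)[Si](C)(C)O[C@@H]1[C@@H]2O[C@]2(C)CC[C@H]2[C@H](C3(C)OCCO3)CC[C@]12C
F6 | step 11 | 3,10α-dimethyl-7β-(2-methyl-1,3-dioxolan-2-yl)-6β-H-hydroazul-2-en-1α-ol | O[C@H]1C=C(C)CC[C@H]2[C@H](C3(C)OCCO3)CC[C@]12C
F7 | step 11 | 3,10α-dimethyl-7β-(2-methyl-1,3-dioxolan-2-yl)-6β-H-hydroazul-2-en-1β-yl 4-nitrobenzoate | O=C(O[C@@H]1C=C(C)CC[C@H]2[C@H](C3(C)OCCO3)CC[C@]12C)c1ccc(cc1)[N+](=O)[O-]
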